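The flavone is opened at C4, a lone carbonyl carbon lying between C4a of ring A and the methoxy-bearing C3 of ring C, and this carbon is supplied as carbon monoxide. One palladium-catalysed carbonylative α-arylation unites an ortho-MOM-protected 3,4-dimethoxyphenyl iodide (ring A with the masked O1), CO and the only enolisable carbon of methoxymethyl 2,4,5-trimethoxyphenyl ketone (C2, C3 and ring B), forming C4a–C4 and C3–C4 together and giving an open-chain 2-methoxy-1,3-diketone. Acid then frees the phenol and closes ring C; oxidative demethylation and reduction of the para-dimethoxy pair of ring B reveal the hydroquinone.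

Key step: step 4

Assumption: the open-chain 2-methoxy-1,3-diketone is treated as a racemic, enolisable keto form, since its central carbon becomes sp2 in the flavone; 1-bromo-2,4,5-trimethoxybenzene and N,2-dimethoxy-N-methylacetamide are taken as catalogue compounds, chosen because Lewis-acid acylation with methoxyacetyl chloride risks decarbonylation of the acylium ion.

Step 1
Reactants: 1 2,3-dimethoxyphenol; 2 chloromethyl methyl ether
Product: 3 1,2-dimethoxy-3-(methoxymethoxy)benzene
Conditions: i-Pr2NEt, CH2Cl2, 0 °C to rt
Reagents that add atoms: none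
Why: Williamson-type O-alkylation of the phenol by the oxocarbenium-like chloromethyl ether should install the MOM acetal, which tolerates organolithiums and the basic coupling and later serves as ortho-director and as acid-labile mask of O1.

Step 2
Reactants: 3 1,2-dimethoxy-3-(methoxymethoxy)benzene
Product: 5 1-iodo-3,4-dimethoxy-2-(methoxymethoxy)benzene, via aryllithium 4 (not isolated)
Conditions: n-BuLi, THF, 0 °C; then I2, THF, −78 °C to rt; aq. Na2S2O3
Reagents that add atoms: iodine, [I][I]
Why: Directed ortho-metalation followed by iodinolysis: the bidentate acetal outranks methoxy as a director and has only one free ortho position (C4 of 3), so n-BuLi should metalate there and I2 should trap the aryllithium at the future C4a.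

Step 3
Reactants: 6 1-bromo-2,4,5-trimethoxybenzene; 7 N,2-dimethoxy-N-methylacetamide
Product: 10 2-methoxy-1-(2,4,5-trimethoxyphenyl)ethan-1-one, via 2,4,5-trimethoxyphenyllithium 8 (not isolated), via lithium hemiaminal adduct 9 (not isolated)
Conditions: n-BuLi, THF, −78 °C; then 7, −78 to 0 °C; 1 M aq. HCl
Reagents that add atoms: none
Why: Bromine–lithium exchange followed by Weinreb ketone synthesis should place the methoxyacetyl group exactly at the carbon that carried bromine, because the chelated tetrahedral adduct 9 resists a second addition and collapses to the ketone only on acidic quench.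

Step 4
Reactants: 5 1-iodo-3,4-dimethoxy-2-(methoxymethoxy)benzene; 10 2-methoxy-1-(2,4,5-trimethoxyphenyl)ethan-1-one; 11 carbon monoxide
Product: 13 1-[3,4-dimethoxy-2-(methoxymethoxy)phenyl]-2-methoxy-3-(2,4,5-trimethoxyphenyl)propane-1,3-dione (racemic at C2; keto–enol mixture), via chloromagnesium enolate 12 (not isolated)
Conditions: Pd(dba)2 (5 mol %), Xantphos (5 mol %), MgCl2, NEt3, CO (1 atm), dioxane, 80 °C; aq. NH4Cl work-up
Reagents that add atoms: none
Why: Zerovalent palladium, formed from Pd(dba)2 and Xantphos, adds oxidatively to the C–I bond of 5 at the future C4a and migratory insertion of CO gives an aroyl complex of divalent palladium in which C4a–C4 already exists, while MgCl2 chelates the carbonyl and α-methoxy oxygens of 10 so that NEt3 can deprotonate it to enolate 12, which replaces iodide on palladium and is C-acylated by reductive elimination to form C3–C4. The closest known reaction type is the palladium-catalysed carbonylative α-arylation of ketones with aryl iodides to 1,3-diketones, a carbonylative relative of enolate arylation, here run with the soft magnesium/amine enolisation familiar from Claisen-type acylations. No ring is closed, and the one new stereocentre (C2 of the diketone) is formed racemic and uncontrolled, which is harmless because it becomes the sp2 carbon C3 of the flavone. The step needs carbonylation to outrun direct arylation, which 1 atm of CO and the fast CO insertion of aroyl precursors from aryl iodides should secure, and it needs acylation on carbon at one site only, which is secured by the single enolisable CH2 of 10, by the chelated magnesium enolate and by the wide bite angle of Xantphos that speeds acyl–carbon reductive elimination. The product should stay bound as its magnesium diketonate until work-up, which shields it from a second acylation and from retro-Claisen cleavage, and the acetal and aryl ethers are inert to the mild base.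

Step 5
Reactants: 13 1-[3,4-dimethoxy-2-(methoxymethoxy)phenyl]-2-methoxy-3-(2,4,5-trimethoxyphenyl)propane-1,3-dione
Product: 16 3,7,8-trimethoxy-2-(2,4,5-trimethoxyphenyl)-4H-chromen-4-one, via phenol diketone 14 (not isolated), via cyclic hemiketal 15 (not isolated)
Conditions: conc. HCl, MeOH, 60 °C
Reagents that add atoms: none
Why: Acid-catalysed acetal cleavage should free the C8a phenol 14, whose oxygen adds 6-exo-trig to the ring B ketone to give hemiketal 15, and acid-catalysed cyclodehydration (the classical flavone closure of ortho-hydroxyaryl 1,3-diketones) then forms the C2=C3 bond of ring C, the direction of closure being unambiguous because only one phenol is free and all aryl methyl ethers survive.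

Step 6
Reactants: 16 3,7,8-trimethoxy-2-(2,4,5-trimethoxyphenyl)-4H-chromen-4-one
Product: 18 diplotrin A [2-(2,5-dihydroxy-4-methoxyphenyl)-3,7,8-trimethoxy-4H-chromen-4-one], via methoxyquinone 17 (not isolated)
Conditions: (NH4)2Ce(NO3)6 (2.5 equiv), MeCN/H2O, 0 °C; then EtOAc, sat. aq. Na2S2O4, rt, under N2
Reagents that add atoms: water, O
Why: Oxidative demethylation by tetravalent cerium (single-electron oxidation of the most electron-rich ring, ipso attack of water at C2' and C5' and loss of two methanol) should convert the para-dimethoxy pair of ring B into 2-methoxy-1,4-benzoquinone 17 while ring A, deactivated by the conjugated C4 carbonyl, stays intact, and dithionite reduction in the work-up then gives the hydroquinone.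

Compound list
1 | 2,3-dimethoxyphenol | COc1cccc(O)c1OC | starting material
2 | chloromethyl methyl ether | COCCl | starting material
3 | 1,2-dimethoxy-3-(methoxymethoxy)benzene | COCOc1cccc(OC)c1OC | intermediate
4 | [3,4-dimethoxy-2-(methoxymethoxy)phenyl]lithium (formed in situ) | COCOc1c([Li])ccc(OC)c1OC | intermediate
5 | 1-iodo-3,4-dimethoxy-2-(methoxymethoxy)benzene | COCOc1c(I)ccc(OC)c1OC | intermediate
6 | 1-bromo-2,4,5-trimethoxybenzene | COc1cc(OC)c(Br)cc1OC | starting material
7 | N,2-dimethoxy-N-methylacetamide | COCC(=O)N(C)OC | starting material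
8 | (2,4,5-trimethoxyphenyl)lithium (formed in situ) | COc1cc(OC)c([Li])cc1OC | intermediate
9 | lithium 2-methoxy-1-[methoxy(methyl)amino]-1-(2,4,5-trimethoxyphenyl)ethan-1-olate (formed in situ, racemic) | COCC(O[Li])(N(C)OC)c1cc(OC)c(OC)cc1OC | intermediate
10 | 2-methoxy-1-(2,4,5-trimethoxyphenyl)ethan-1-one | COCC(=O)c1cc(OC)c(OC)cc1OC | intermediate
11 | carbon monoxide | [C-]#[O+] | starting material
12 | chloromagnesium (Z)-2-methoxy-1-(2,4,5-trimethoxyphenyl)ethen-1-olate (formed in situ; chelated geometry assumed) | CO/C=C(\O[Mg]Cl)c1cc(OC)c(OC)cc1OC | intermediate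
13 | 1-[3,4-dimethoxy-2-(methoxymethoxy)phenyl]-2-methoxy-3-(2,4,5-trimethoxyphenyl)propane-1,3-dione (racemic, enolisable) | COCOc1c(C(=O)C(OC)C(=O)c2cc(OC)c(OC)cc2OC)ccc(OC)c1OC | intermediate
14 | 1-(2-hydroxy-3,4-dimethoxyphenyl)-2-methoxy-3-(2,4,5-trimethoxyphenyl)propane-1,3-dione (formed in situ, racemic) | COc1ccc(C(=O)C(OC)C(=O)c2cc(OC)c(OC)cc2OC)c(O)c1OC | intermediate
15 | 2-hydroxy-3,7,8-trimethoxy-2-(2,4,5-trimethoxyphenyl)chroman-4-one (formed in situ, racemic diastereomer mixture) | COC1C(=O)c2ccc(OC)c(OC)c2OC1(O)c1cc(OC)c(OC)cc1OC | intermediate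
16 | 3,7,8-trimethoxy-2-(2,4,5-trimethoxyphenyl)-4H-chromen-4-one | COc1cc(OC)c(-c2oc3c(OC)c(OC)ccc3c(=O)c2OC)cc1OC | intermediate
17 | 2-methoxy-5-(3,7,8-trimethoxy-4-oxo-4H-chromen-2-yl)cyclohexa-2,5-diene-1,4-dione (formed in situ) | COC1=CC(=O)C(-c2oc3c(OC)c(OC)ccc3c(=O)c2OC)=CC1=O | intermediate
18 | diplotrin A, 2-(2,5-dihydroxy-4-methoxyphenyl)-3,7,8-trimethoxy-4H-chromen-4-one (no stereocentres) | COc1cc(O)c(-c2oc3c(OC)c(OC)ccc3c(=O)c2OC)cc1O | target

Total step count: 6. Longest linear sequence: 5 steps (1, 2, 4, 5, 6); step 3 is the second branch of the convergent route.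

Steps most likely to fail

Step 4 (key step). Soft enolisation of the ketone may be too slow to intercept the aroylpalladium species. Reduction or homocoupling of the iodide, direct arylation without CO, or acylation on the enolate oxygen could then take over. The fallback is a classical crossed Claisen acylation, which sets out from MOM ether 3 and ketone 10 and comes back at diketone 13. Compound 3 is lithiated as in step 2 and aryllithium 4 is added to excess ClCO2Me at −78 °C to give methyl 3,4-dimethoxy-2-(methoxymethoxy)benzoate F1. Ketone 10 is deprotonated with LiN(SiMe3)2 (2.2 equiv, THF, −78 °C) and condensed with F1 on warming to rt. Deprotonation of the product drives the condensation, and a mild acidic work-up should deliver 13.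

Step 6. The single-electron oxidation may not stay on ring B. Conjugation of ring B with the electron-poor pyranone narrows its gap to the veratrole-type ring A, so over-oxidation of ring A, ring nitration or ortho-quinone formation by loss of the C4' methyl group could compete. The fallback avoids the oxidation by carrying the two hydroquinone oxygens as benzyl ethers; it sets out from aryl iodide 5 and amide 7 and comes back at target 18. Commercial 2-methoxybenzene-1,4-diol is benzylated (BnBr, K2CO3, DMF, under N2) to 1,4-bis(benzyloxy)-2-methoxybenzene F2. Bromination para to the methoxy group (NBS, MeCN, 0 °C) gives 1,4-bis(benzyloxy)-2-bromo-5-methoxybenzene F3. Treatment as in step 3 (n-BuLi, then 7) gives 1-[2,5-bis(benzyloxy)-4-methoxyphenyl]-2-methoxyethan-1-one F4. The carbonylative coupling of step 4 with 5 should give 1-[2,5-bis(benzyloxy)-4-methoxyphenyl]-3-[3,4-dimethoxy-2-(methoxymethoxy)phenyl]-2-methoxypropane-1,3-dione F5. HCl in MeOH as in step 5, to which benzyl ethers are stable, should give 2-[2,5-bis(benzyloxy)-4-methoxyphenyl]-3,7,8-trimethoxy-4H-chromen-4-one F6. Hydrogenolysis (H2, Pd/C, EtOAc/MeOH, rt) should then release 18 directly.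

Step 2. Metalation may be incomplete or not exclusive at the position next to the acetal. Competing deprotonation beside the outer methoxy group (C6 of 3) would give a regioisomeric iodide that is hard to separate. The fallback places the halogen by phenol-directed electrophilic substitution; it sets out from phenol 1 and comes back at aryllithium 4 and hence at 5. Phenol 1 is brominated ortho to the hydroxyl group with Br2 and t-BuNH2 in toluene at −78 °C (amine-mediated ortho-bromination of phenols) to give 6-bromo-2,3-dimethoxyphenol F7. Protection with 2 as in step 1 gives 1-bromo-3,4-dimethoxy-2-(methoxymethoxy)benzene F8. Bromine–lithium exchange (n-BuLi, THF, −78 °C) then generates 4 regiospecifically, and the I2 quench of step 2 should give 5.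

Further compounds
F1 | step 4 | methyl 3,4-dimethoxy-2-(methoxymethoxy)benzoate | COCOc1c(C(=O)OC)ccc(OC)c1OC
F2 | step 6 | 1,4-bis(benzyloxy)-2-methoxybenzene | COc1cc(OCc2ccccc2)ccc1OCc1ccccc1
F3 | step 6 | 1,4-bis(benzyloxy)-2-bromo-5-methoxybenzene | COc1cc(OCc2ccccc2)c(Br)cc1OCc1ccccc1
F4 | step 6 | 1-[2,5-bis(benzyloxy)-4-methoxyphenyl]-2-methoxyethan-1-one | COCC(=O)c1cc(OCc2ccccc2)c(OC)cc1OCc1ccccc1
F5 | step 6 | 1-[2,5-bis(benzyloxy)-4-methoxyphenyl]-3-[3,4-dimethoxy-2-(methoxymethoxy)phenyl]-2-methoxypropane-1,3-dione (racemic) | COCOc1c(C(=O)C(OC)C(=O)c2cc(OCc3ccccc3)c(OC)cc2OCc2ccccc2)ccc(OC)c1OC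
F6 | step 6 | 2-[2,5-bis(benzyloxy)-4-methoxyphenyl]-3,7,8-trimethoxy-4H-chromen-4-one | COc1cc(OCc2ccccc2)c(-c2oc3c(OC)c(OC)ccc3c(=O)c2OC)cc1OCc1ccccc1
F7 | step 2 | 6-bromo-2,3-dimethoxyphenol | COc1ccc(Br)c(O)c1OC
F8 | step 2 | 1-bromo-3,4-dimethoxy-2-(methoxymethoxy)benzene | COCOc1c(Br)ccc(OC)c1OC
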